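Percent of the charge per day is the unit to read these runs in.

| setting | south-east | south-west | oak | ash |
|---|---|---|---|---|
| substrate | 24 mM | 24 mM | 24 mM | 24 mM |
| partner | 25.2 mM | 25.2 mM | 25.2 mM | 25.2 mM |
| rival reagent | 32 mM | 72 mM | 48.0 mM | 48.0 mM |
| temperature | 85 °C | 102 °C | 115 °C | 90 °C |
| remark | run made earlier | run made earlier |  |  |
| time |  |  | 2.5 d | 2.5 d |

| run | time / d | target / % |
|---|---|---|
| south-east | 3.00 | 83.8 |
| south-east | 6.00 | 83.6 |
| south-east | 8.00 | 81.6 |
| south-east | 12.0 | 79.6 |
| south-west | 1.25 | 65.2 |
| south-west | 2.50 | 61.1 |
| south-west | 3.00 | 59.4 |
| south-west | 5.00 | 52.5 |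
| south-west | 6.00 | 49.1 |

(readings scatter by 0.3 percentage points)
- a reading or a percentage of target counts all its forms, free or not
* the flask that comes out highest in amount of target, in percent of the substrate charged, or "all alike" when all lie within 1.5 percentage points (oak / ash / all alike)
* target at the end, in percent of the substrate charged, oak
* target at the end, in percent of the substrate charged, ash

The south-west run falls 0.0328 /d early and 0.0340 /d late, as shares of the charge. The slope stays about the same, though target shrinks by a quarter. So I read the fall in the south-west run as zero order in target: over these readings the rate does not follow the total amount of target. Over all its readings the south-west run falls 0.0339 /d, and the south-east run 0.00467 /d. I assume the rate follows [rival reagent]. Per mM, the hotter run is then faster by 3.23, and I carry that factor along 1/T.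

Z = rate per mM × [rival reagent] × t

oak: Z = 0.129
ash: Z = 0.0250

Call Z the fall number: the share of the charge that target is reckoned to lose by the end, if the fall runs straight from zero time.

Is one number enough? No. Running the lines back gives starting heights of 85.2% for south-east and 69.4% for south-west, so on these lines the two earlier runs stand apart at zero time, before any fall. So I also scale the odds of substrate missing target with [rival reagent] and the same 1/T position:

oak: height 75.8%, end 62.9%
ash: height 78.7%, end 76.2%

The forecast says ash, with 55% for oak and 77% for ash, and one of its grounds reads “Assuming decay is first order in rival”. My oak stands 7.9 percentage points above its figure.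

The flasks give 60.2% for oak and 77.4% for ash, so ash comes out highest.

    crystals ⇌ target, rate k1*(cs1 - [target]) while solid is left; crystals form when [target] > cs1 (solubility = 0.420 mM, k = 0.00110 /s)
    substrate + rival reagent → side product (k = 1.50 × 10⁻⁴ /M/s, Ea = 99.0 kJ/mol)
    substrate + partner → target (k = 0.00230 /M/s, Ea = 71.0 kJ/mol)
    rival reagent + target → over-reaction product (k = 1.90 × 10⁻⁴ /M/s, Ea = 65.0 kJ/mol)
    (constants at 90 °C)

At the end of oak, crystals hold nearly all of the target, 58.5% of 60.2%, and over-reaction product stands at 13.3% against a Z of 0.129. For ash left ten times as long, the reckoned Z is 0.250, and after 25.0 d its over-reaction product stands at 29.1%, with target at 52.4%.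

(The data were computed with constants of no real substance; noise was put on by code.)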